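## The problem

The target is the bis-acetate of an aryltetralin lignan of the lyoniresinol type. Ring A is a benzene with OMe, OH and OMe on C6, C7 and C8 and a single hydrogen on C5. Ring B carries three contiguous stereocentres, all trans (1S,2R,3R): the aryl group on C1 and acetoxymethyl groups on C2 and C3. Ring C is a 4-hydroxy-3,5-dimethoxyphenyl group. The trans C2/C3 pair can be set first and then used to control C1, because a nucleophile adding to a planar C1 cation approaches anti to the C2 substituent. C1 is benzylic to a ring with ortho and para methoxy groups, so a cation forms there easily; this allows ring C to be attached, but the cation can also lose the C2 proton. Two primary acetates must end beside two free phenols, so the last phenol cannot be freed by base or hydrolysis, and an oxygen β to the C1 ketone can be lost by elimination on the way. Ring A needs three different oxygen substituents on adjacent carbons in a fixed order. The feature that makes the key step possible is that C5(H)–C6(OMe)–C7(O)–C8(O) is a 1,2,3-trioxygenated butadiene, while C4a and C8a are the β- and α-carbons of a cyclohexenone whose carbonyl is C1, so ring A can be made by cycloaddition and aromatisation on a ring B enone that already holds C2 and C3.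

## Retrosynthesis

**C7–O benzyl.** Target 23 is traced to its C7 benzyl ether 22. Hydrogenolysis is the one unmasking that is neutral and leaves primary acetates untouched, so benzyl is the group carried on the C7 oxygen from the start.

**C1–aryl bond.** Cutting this bond turns 22 into the C1 acetate 20 and commercial 2,6-dimethoxyphenol 21. The neighbouring cut, C1–C8a (cyclisation of a diarylmethyl cation onto ring A), would leave C2/C3 to be built on an open chain and ring A to be made separately. The chosen cut removes one stereocentre and a whole ring in one step. The forward reaction is a Friedel–Crafts alkylation through the C1 cation; it must be trans-selective and must go para to the phenol hydroxyl.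

**Functional group changes on ring B.** Triacetate 20 comes from benzylic alcohol 18 by silyl-to-acetate exchange through triol 19, 18 from ketone 17, and 17 from the chelated C8 phenol 16 by O-methylation. Silyl ethers rather than acetates are carried through the ketone stage because a β-acetoxy ketone would lose acetic acid under any base, whereas silyloxide is a poor leaving group.

**Ring A (key disconnection).** Cutting C4a–C5 and C8–C8a of 16 gives bromoenone 10 and the tetra-oxygenated diene 14. A Friedel–Crafts acylation closing C1–C8a was the neighbouring option; it would need the stereodefined C2/C3 chain attached to a preformed arene and would still have to differentiate the C7 oxygen from its neighbours. The cycloaddition instead places OMe on C6, OBn on C7 and a free, chelated OH on C8 in one operation and leaves the C1 ketone for the later arylation. The precursors are a monocyclic enone with only the C2/C3 stereocentres and an acyclic diene. The forward reaction needs regiocontrol only, since every centre it creates is lost on aromatisation.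

**Bromoenone 10.** 10 comes from enone 9 by bromination and dehydrobromination, and 9 from allylic alcohol 8 by oxidation. 8 is traced to the C2-symmetric cyclohexene 7. A radical-type allylic oxidation of 7 would pass through an allyl radical that can take oxygen at either end and so give two regioisomeric enones. The ene/[2,3] sequence of SeO2 returns the double bond to its place and puts oxygen on the carbon next to a stereocentre; because the two allylic CH2 groups of 7 are homotopic, one constitutional isomer results. 7 comes from diol 6, and 6 from diester 5, the Diels–Alder adduct of buta-1,3-diene 4 with di-(+)-menthyl fumarate 3, made from fumaric acid 1 and (+)-menthol 2. The auxiliary sets both stereocentres in one step and is recovered.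

**Diene 14.** 14 is the silyl dienol ether of the β-methoxy enoate 13, which comes from β-keto ester 12 by O-methylation, and 12 from methyl benzyloxyacetate 11 by C-acetylation. The benzyl group enters here and is not removed until the last step.

## Roads not taken

Alternative 1: The cut is C2–C3 together with C1–C8a. In the forward step a laccase with O2 would oxidise two molecules of the N-sinapoyl oxazolidinone A1 (auxiliary enantiomer chosen for the C1/C2 configuration of A2) to phenoxy radicals that couple at the carbons α to the carbonyl groups. One quinone methide re-aromatises and its ring attacks the other at C1, closing ring B to give the dihydronaphthalene bis-imide A2. Its merits are large: the whole carbon skeleton, both aryl rings with their native oxygen pattern and the trans C1/C2 relationship arise in one step, with no phenol protection. The weak points for this target come afterwards. Face selection in a radical–radical coupling rests on two auxiliaries that are free to rotate. The electron-rich product can be oxidised further by the enzyme. C3 must then be set by reducing the conjugated C3=C4 bond. Finally, two primary alcohols must be acetylated beside two free phenols, which acylate more readily. Alternative 1 would be clearly shorter and more atom-economical. The chosen plan sets against it stereocentres that are each controlled by an adjacent centre or by a recoverable auxiliary, and a protecting-group order that gives acetates and free phenols without a selective acylation.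

Alternative 2: The cut is C2–C9 together with C1–aryl on the enantiopure dihydronaphthalene A3. In the forward step, under Ir[dF(CF3)ppy]2(dtbbpy)PF6 and NiBr2(dme) with 4,4'-di-tert-butyl-2,2'-bipyridine, the acetoxymethyl radical from the trifluoroborate A4 would add to C2, and the C1 benzylic radical would be arylated by nickel with the aryl bromide A5. This gives the dibenzyl ether A6, one hydrogenolysis from 23. Two C–C bonds and two stereocentres are made at the latest possible stage with the acetates already in place; in convergence this is as good as or better than the chosen plan. Its weak points: A3 still needs the full ring A pattern and the C3 centre as a single enantiomer, so the ring A problem is not solved but moved. An oxygen-substituted primary radical adding to an electron-rich styrene is polarity-mismatched. The C1 radical is flanked by the C8 methoxy group when it meets nickel. Both new centres depend on 1,2-induction in radical steps. The chosen plan sets against it polar, polarity-matched bond formations and an explicit construction of ring A.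

Alternative 3: The cut is C4a–C4 together with C2–C3, closing ring B. Zerovalent palladium from Pd(OAc)2 and PPh3 would insert into the C–I bond of the iodoaryl malonate A7, the arylpalladium would add to a terminal carbon of butadiene 4, and the malonate anion would attack the π-allyl intermediate to give the vinyl tetralin diester A8. Ring A comes from a cheap gallate-type arene rather than from a sensitive diene, which is a real advantage, and butadiene supplies C3 and C4 with a vinyl handle. Its weak points: A7 must be made enantiopure with a crowded diarylmethine. The C3 centre depends on 1,3-induction from C1 during π-allyl capture. The product still needs ozonolysis, decarboxylation with control of C2, two reductions, acetylation and debenzylation. The length would be comparable. The chosen plan sets against it 1,2-stereocontrol at every centre and no malonate or vinyl adjustments.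

Key step: step 11

## Route

Assumption: the aluminium-promoted Diels–Alder reaction of a dimenthyl fumarate is taken to occur on the face of the s-trans, syn-periplanar ester conformer remote from the isopropyl groups, so that the (−)-menthyl ester leads to the (1S,2S) diester and the (+)-menthyl ester to the (1R,2R) diester needed here.

Step 1
Reactants: 1 fumaric acid; 2 (+)-menthol, (1S,2R,5S)-2-isopropyl-5-methylcyclohexan-1-ol
Product: 3 di-(+)-menthyl fumarate
Conditions: 2 (2.1 equiv), TsOH·H2O (cat.), PhMe, reflux, Dean–Stark
Reagents that add atoms: none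
Why: Fischer esterification driven by azeotropic removal of water; the E alkene and the auxiliary stereocentres are not touched.

Step 2
Reactants: 3 di-(+)-menthyl fumarate; 4 buta-1,3-diene
Product: 5 di-(+)-menthyl (1R,2R)-cyclohex-4-ene-1,2-dicarboxylate
Conditions: Et2AlCl (2 equiv), 4 (excess), PhMe–hexane, −40 °C; 1 M HCl work-up; recrystallisation
Reagents that add atoms: none
Why: Lewis-acid-promoted Diels–Alder reaction of a C2-symmetric chiral fumarate; the isopropyl groups of both menthyl esters cover the same face of the aluminium-bound dienophile, so the diene adds to the open face and sets both centres as 1R,2R, while the trans relationship follows from the E alkene. The crystalline adduct can be brought to diastereomeric purity.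

Step 3
Reactants: 5 di-(+)-menthyl (1R,2R)-cyclohex-4-ene-1,2-dicarboxylate
Product: 6 [(1R,2R)-cyclohex-4-ene-1,2-diyl]dimethanol
Conditions: LiAlH4, THF, 0 °C to reflux; H2O/NaOH work-up
Reagents that add atoms: none
Why: Hydride reduction of both esters to primary alcohols, faster than any epimerisation of the α-centres; the auxiliary is recovered as 2.

Step 4
Reactants: 6 [(1R,2R)-cyclohex-4-ene-1,2-diyl]dimethanol
Product: 7 (4R,5R)-4,5-bis[(tert-butyldimethylsilyloxy)methyl]cyclohexene
Conditions: TBSCl (2.3 equiv), imidazole, DMF, rt
Reagents that add atoms: tert-butyldimethylsilyl chloride, CC(C)(C)[Si](C)(C)Cl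
Why: Standard silylation of primary alcohols; the silyl ethers withstand the oxidations, the bromination and the cycloaddition, and silyloxide is a poor leaving group β to the later ketone.

Step 5
Reactants: 7 (4R,5R)-4,5-bis[(tert-butyldimethylsilyloxy)methyl]cyclohexene
Product: 8 (5R,6R)-5,6-bis[(tert-butyldimethylsilyloxy)methyl]cyclohex-2-en-1-ol (C1 epimers)
Conditions: SeO2 (0.5 equiv), t-BuOOH (3 equiv), CH2Cl2, rt
Reagents that add atoms: selenium dioxide, O=[Se]=O; tert-butyl hydroperoxide, CC(C)(C)OO
Why: Allylic hydroxylation by SeO2 (ene reaction, then [2,3]-sigmatropic shift) returns the double bond to its original position, so oxygen lands on the allylic carbon next to a stereocentre; the two allylic CH2 groups are homotopic, so one constitutional isomer forms. The carbinol configuration is irrelevant, and any enone formed directly is carried into step 6.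

Step 6
Reactants: 8 (5R,6R)-5,6-bis[(tert-butyldimethylsilyloxy)methyl]cyclohex-2-en-1-ol
Product: 9 (5R,6R)-5,6-bis[(tert-butyldimethylsilyloxy)methyl]cyclohex-2-en-1-one
Conditions: Dess–Martin periodinane, CH2Cl2, 0 °C to rt
Reagents that add atoms: none
Why: Dess–Martin oxidation of a secondary allylic alcohol under near-neutral conditions; C6 becomes enolisable, but its trans, diequatorial arrangement with C5 is the stable one.

Step 7
Reactants: 9 (5R,6R)-5,6-bis[(tert-butyldimethylsilyloxy)methyl]cyclohex-2-en-1-one
Product: 10 (5R,6R)-2-bromo-5,6-bis[(tert-butyldimethylsilyloxy)methyl]cyclohex-2-en-1-one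
Conditions: Br2, CH2Cl2, 0 °C; then Et3N, 0 °C to rt
Reagents that add atoms: bromine, BrBr
Why: Bromine addition to the enone followed by amine-induced loss of HBr from the α,β-dibromide is the standard route to 2-bromo enones; Et3N is too weak to expel the β-silyloxy group.

Step 8
Reactants: 11 methyl 2-(benzyloxy)acetate
Product: 12 methyl 2-(benzyloxy)-3-oxobutanoate (racemic)
Conditions: LiN(SiMe3)2, THF, −78 °C; AcCl (0.5 equiv per enolate), −78 °C; aq. NH4Cl
Reagents that add atoms: acetyl chloride, CC(Cl)=O
Why: Crossed Claisen acylation of the lithium ester enolate on carbon; the second enolate equivalent takes the acidic proton of the β-keto ester, and that half of 11 is recovered.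

Step 9
Reactants: 12 methyl 2-(benzyloxy)-3-oxobutanoate
Product: 13 methyl 2-(benzyloxy)-3-methoxybut-2-enoate (E/Z mixture)
Conditions: HC(OMe)3, H2SO4 (cat.), MeOH, 50 °C; distillation
Reagents that add atoms: trimethyl orthoformate, COC(OC)OC
Why: Acid-catalysed ketalisation of the ketone and loss of methanol give the β-methoxy enoate, which excludes C-methylation; the alkene geometry is irrelevant because the next step makes a terminal CH2.

Step 10
Reactants: 13 methyl 2-(benzyloxy)-3-methoxybut-2-enoate
Product: 14 2-(benzyloxy)-1,3-dimethoxy-1-(trimethylsilyloxy)buta-1,3-diene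
Conditions: LiN(i-Pr)2, THF, −78 °C; Me3SiCl, −78 °C to rt; filtration, distillation under reduced pressure, used at once
Reagents that add atoms: chlorotrimethylsilane, C[Si](C)(C)Cl
Why: γ-Deprotonation of the vinylogous ester and O-silylation of the dienolate, the standard preparation of 1-alkoxy-1-silyloxy-3-alkoxybutadienes; the γ-methyl protons are far more acidic than the benzylic ether protons.

Step 11
Reactants: 10 (5R,6R)-2-bromo-5,6-bis[(tert-butyldimethylsilyloxy)methyl]cyclohex-2-en-1-one; 14 2-(benzyloxy)-1,3-dimethoxy-1-(trimethylsilyloxy)buta-1,3-diene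
Product: 16 (2R,3R)-7-(benzyloxy)-8-hydroxy-6-methoxy-2,3-bis[(tert-butyldimethylsilyloxy)methyl]-3,4-dihydronaphthalen-1(2H)-one, via bromo ketal cycloadduct 15 (not isolated)
Conditions: 14 (2.5 equiv), PhMe, 90 °C, sealed tube; then Et3N, rt; then SiO2, wet CH2Cl2, rt
Reagents that add atoms: none
Why: The ketene acetal diene 14 adds to the α-bromo enone 10 in a normal-demand, strongly asynchronous Diels–Alder reaction, its CH2 terminus bonding to the enone β-carbon (C4a–C5) ahead of the acetal carbon to the brominated α-carbon (C8–C8a), to give bromo ketal 15. Ring A thus closes as a six-membered carbocycle by intermolecular [4+2] cycloaddition, which at the stepwise limit is a Michael addition followed by closure of the bromo enolate onto the oxocarbenium carbon. 15 then aromatises: the C8 mixed ketal ionises and the C5 proton is lost with expulsion of methanol, HBr is lost across C4a–C8a and taken up by Et3N, and hydrolytic work-up removes the silyl group to leave the C8 phenol hydrogen-bonded to the C1 ketone. The closest known reaction type is the cycloaddition–aromatisation of 1-alkoxy-1-silyloxy-3-alkoxybutadienes with α-halo quinones and of silyloxy dienes with 2-halocycloalkenones; the diene here carries one more alkoxy group. No new stereocentre survives, since the three centres created in 15 (C4a, C8, C8a) are erased, so neither endo/exo nor facial selectivity matters. The selectivity needed is regiochemical and follows from polarisation: the largest HOMO coefficient of 14 is at its CH2 terminus and the largest LUMO coefficient of 10 at the β-carbon, which places OMe on C6, OBn on C7 and OH on C8. C2 and C3 are spectators; C2 is α to the ketone, but its trans, diequatorial arrangement is the stable one.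

Step 12
Reactants: 16 (2R,3R)-7-(benzyloxy)-8-hydroxy-6-methoxy-2,3-bis[(tert-butyldimethylsilyloxy)methyl]-3,4-dihydronaphthalen-1(2H)-one
Product: 17 (2R,3R)-7-(benzyloxy)-6,8-dimethoxy-2,3-bis[(tert-butyldimethylsilyloxy)methyl]-3,4-dihydronaphthalen-1(2H)-one
Conditions: MeI (excess), Ag2O, CH2Cl2, 40 °C, dark
Reagents that add atoms: iodomethane, CI
Why: Silver-oxide-mediated O-methylation (Purdie type) is the usual method for chelated peri-hydroxy ketones and avoids a soluble strong base that could enolise C2 and expel the β-silyloxy group.

Step 13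
Reactants: 17 (2R,3R)-7-(benzyloxy)-6,8-dimethoxy-2,3-bis[(tert-butyldimethylsilyloxy)methyl]-3,4-dihydronaphthalen-1(2H)-one
Product: 18 (2R,3R)-7-(benzyloxy)-6,8-dimethoxy-2,3-bis[(tert-butyldimethylsilyloxy)methyl]-1,2,3,4-tetrahydronaphthalen-1-ol (C1 epimers)
Conditions: NaBH4, MeOH–THF, 0 °C to rt
Reagents that add atoms: none
Why: Borohydride reduction of the aryl ketone; the carbinol configuration does not matter because C1 is ionised in step 15, and C2 can no longer epimerise or eliminate.

Step 14
Reactants: 18 (2R,3R)-7-(benzyloxy)-6,8-dimethoxy-2,3-bis[(tert-butyldimethylsilyloxy)methyl]-1,2,3,4-tetrahydronaphthalen-1-ol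
Product: 20 [(2R,3R)-1-acetoxy-7-(benzyloxy)-6,8-dimethoxy-1,2,3,4-tetrahydronaphthalene-2,3-diyl]dimethanediyl diacetate (C1 epimers), via triol 19 (not isolated)
Conditions: Bu4NF (2.5 equiv), THF, 0 °C to rt; then Ac2O (excess), Et3N, DMAP (cat.), rt
Reagents that add atoms: acetic anhydride, CC(=O)OC(C)=O
Why: Fluoride desilylation under basic conditions spares the acid-sensitive benzylic alcohol, and acylation of the three hydroxyls in the same flask installs the two target acetates and turns C1–OH into a leaving group.

Step 15
Reactants: 20 [(2R,3R)-1-acetoxy-7-(benzyloxy)-6,8-dimethoxy-1,2,3,4-tetrahydronaphthalene-2,3-diyl]dimethanediyl diacetate; 21 2,6-dimethoxyphenol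
Product: 22 [(1S,2R,3R)-7-(benzyloxy)-1-(4-hydroxy-3,5-dimethoxyphenyl)-6,8-dimethoxy-1,2,3,4-tetrahydronaphthalene-2,3-diyl]dimethanediyl diacetate
Conditions: 21 (4 equiv), BF3·OEt2 (0.3 equiv), CH2Cl2, −40 to 0 °C
Reagents that add atoms: none
Why: Friedel–Crafts alkylation through the C1 cation, which the C6 and C8 methoxy groups stabilise, so both epimers of 20 converge; the phenol reacts para to its hydroxyl, the only position not flanked by a substituent. The arene enters anti to the C2 acetoxymethyl group (which may also shield the syn face as a six-membered acetoxonium ion), setting C1 as S, trans to C2, as in the arylation of aryltetralin lignan benzylic alcohols with phenols.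

Step 16
Reactants: 22 [(1S,2R,3R)-7-(benzyloxy)-1-(4-hydroxy-3,5-dimethoxyphenyl)-6,8-dimethoxy-1,2,3,4-tetrahydronaphthalene-2,3-diyl]dimethanediyl diacetate
Product: 23 [(1S,2R,3R)-7-hydroxy-1-(4-hydroxy-3,5-dimethoxyphenyl)-6,8-dimethoxy-1,2,3,4-tetrahydronaphthalene-2,3-diyl]dimethanediyl diacetate (target)
Conditions: H2 (1 atm), Pd/C, EtOAc, rt
Reagents that add atoms: none
Why: Catalytic hydrogenolysis of the aryl benzyl ether is neutral and leaves the primary acetates, the free phenol and the diarylmethine C1 untouched.

## Compound list

1 | fumaric acid | OC(=O)/C=C/C(=O)O | starting material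
2 | (+)-menthol, (1S,2R,5S)-2-isopropyl-5-methylcyclohexan-1-ol | CC(C)[C@H]1CC[C@H](C)C[C@@H]1O | starting material
3 | di-(+)-menthyl fumarate | CC(C)[C@H]1CC[C@H](C)C[C@@H]1OC(=O)/C=C/C(=O)O[C@H]1C[C@@H](C)CC[C@@H]1C(C)C | intermediate
4 | buta-1,3-diene | C=CC=C | starting material
5 | di-(+)-menthyl (1R,2R)-cyclohex-4-ene-1,2-dicarboxylate | CC(C)[C@H]1CC[C@H](C)C[C@@H]1OC(=O)[C@@H]1CC=CC[C@H]1C(=O)O[C@H]1C[C@@H](C)CC[C@@H]1C(C)C | intermediate
6 | [(1R,2R)-cyclohex-4-ene-1,2-diyl]dimethanol | OC[C@@H]1CC=CC[C@H]1CO | intermediate
7 | (4R,5R)-4,5-bis[(tert-butyldimethylsilyloxy)methyl]cyclohexene | CC(C)(C)[Si](C)(C)OC[C@@H]1CC=CC[C@H]1CO[Si](C)(C)C(C)(C)C | intermediate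
8 | (5R,6R)-5,6-bis[(tert-butyldimethylsilyloxy)methyl]cyclohex-2-en-1-ol (C1 epimers) | OC1C=CC[C@@H](CO[Si](C)(C)C(C)(C)C)[C@@H]1CO[Si](C)(C)C(C)(C)C | intermediate
9 | (5R,6R)-5,6-bis[(tert-butyldimethylsilyloxy)methyl]cyclohex-2-en-1-one | O=C1C=CC[C@@H](CO[Si](C)(C)C(C)(C)C)[C@@H]1CO[Si](C)(C)C(C)(C)C | intermediate
10 | (5R,6R)-2-bromo-5,6-bis[(tert-butyldimethylsilyloxy)methyl]cyclohex-2-en-1-one | O=C1C(Br)=CC[C@@H](CO[Si](C)(C)C(C)(C)C)[C@@H]1CO[Si](C)(C)C(C)(C)C | intermediate
11 | methyl 2-(benzyloxy)acetate | COC(=O)COCc1ccccc1 | starting material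
12 | methyl 2-(benzyloxy)-3-oxobutanoate (racemic) | COC(=O)C(OCc1ccccc1)C(C)=O | intermediate
13 | methyl 2-(benzyloxy)-3-methoxybut-2-enoate (E/Z mixture) | COC(=O)C(OCc1ccccc1)=C(C)OC | intermediate
14 | 2-(benzyloxy)-1,3-dimethoxy-1-(trimethylsilyloxy)buta-1,3-diene | C=C(OC)C(OCc1ccccc1)=C(OC)O[Si](C)(C)C | intermediate
15 | (2R,3R)-7-(benzyloxy)-8a-bromo-6,8-dimethoxy-2,3-bis[(tert-butyldimethylsilyloxy)methyl]-8-(trimethylsilyloxy)-3,4,4a,5,8,8a-hexahydronaphthalen-1(2H)-one (cis-fused; C4a, C8 and C8a unassigned; not isolated) | O=C1C2(Br)C(CC(OC)=C(OCc3ccccc3)C2(OC)O[Si](C)(C)C)C[C@@H](CO[Si](C)(C)C(C)(C)C)[C@@H]1CO[Si](C)(C)C(C)(C)C | intermediate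
16 | (2R,3R)-7-(benzyloxy)-8-hydroxy-6-methoxy-2,3-bis[(tert-butyldimethylsilyloxy)methyl]-3,4-dihydronaphthalen-1(2H)-one | O=C1c2c(cc(OC)c(OCc3ccccc3)c2O)C[C@@H](CO[Si](C)(C)C(C)(C)C)[C@@H]1CO[Si](C)(C)C(C)(C)C | intermediate
17 | (2R,3R)-7-(benzyloxy)-6,8-dimethoxy-2,3-bis[(tert-butyldimethylsilyloxy)methyl]-3,4-dihydronaphthalen-1(2H)-one | O=C1c2c(cc(OC)c(OCc3ccccc3)c2OC)C[C@@H](CO[Si](C)(C)C(C)(C)C)[C@@H]1CO[Si](C)(C)C(C)(C)C | intermediate
18 | (2R,3R)-7-(benzyloxy)-6,8-dimethoxy-2,3-bis[(tert-butyldimethylsilyloxy)methyl]-1,2,3,4-tetrahydronaphthalen-1-ol (C1 epimers) | OC1c2c(cc(OC)c(OCc3ccccc3)c2OC)C[C@@H](CO[Si](C)(C)C(C)(C)C)[C@@H]1CO[Si](C)(C)C(C)(C)C | intermediate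
19 | (2R,3R)-7-(benzyloxy)-2,3-bis(hydroxymethyl)-6,8-dimethoxy-1,2,3,4-tetrahydronaphthalen-1-ol (C1 epimers; not isolated) | OC1c2c(cc(OC)c(OCc3ccccc3)c2OC)C[C@@H](CO)[C@@H]1CO | intermediate
20 | [(2R,3R)-1-acetoxy-7-(benzyloxy)-6,8-dimethoxy-1,2,3,4-tetrahydronaphthalene-2,3-diyl]dimethanediyl diacetate (C1 epimers) | CC(=O)OC1c2c(cc(OC)c(OCc3ccccc3)c2OC)C[C@@H](COC(C)=O)[C@@H]1COC(C)=O | intermediate
21 | 2,6-dimethoxyphenol | COc1cccc(OC)c1O | starting material
22 | [(1S,2R,3R)-7-(benzyloxy)-1-(4-hydroxy-3,5-dimethoxyphenyl)-6,8-dimethoxy-1,2,3,4-tetrahydronaphthalene-2,3-diyl]dimethanediyl diacetate | COc1cc([C@H]2c3c(cc(OC)c(OCc4ccccc4)c3OC)C[C@@H](COC(C)=O)[C@@H]2COC(C)=O)cc(OC)c1O | intermediate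
23 | [(1S,2R,3R)-7-hydroxy-1-(4-hydroxy-3,5-dimethoxyphenyl)-6,8-dimethoxy-1,2,3,4-tetrahydronaphthalene-2,3-diyl]dimethanediyl diacetate | COc1cc([C@H]2c3c(cc(OC)c(O)c3OC)C[C@@H](COC(C)=O)[C@@H]2COC(C)=O)cc(OC)c1O | target

## Step count and least certain steps

Total: 16 steps. Longest linear sequence: 13 steps (steps 1–7 and 11–16); steps 8–10 form the three-step diene branch.

**Step 11 (key step).** The cycloaddition may be too slow on a trisubstituted α-bromo enone at temperatures the ketene acetal tolerates, so that hydrolysis or silyl transfer of the diene, or stalling at the open-chain Michael stage, takes over; aromatisation may also be incomplete. The fallback forms the same two bonds in two operations. It sets out from 10 and 14 and returns at 16. A Mukaiyama–Michael addition (Me3SiOTf cat., CH2Cl2, −78 °C, then dilute acid) would give methyl 2-(benzyloxy)-4-{(4R,5R)-2-bromo-4,5-bis[(tert-butyldimethylsilyloxy)methyl]-3-oxocyclohexyl}-3-methoxybut-2-enoate F1. KOt-Bu in THF would then remove HBr and close C8–C8a by intramolecular Claisen condensation of the extended enolate onto the ester, and the dienone so formed tautomerises to 16.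

**Step 5.** Allylic hydroxylation of an unactivated 1,2-disubstituted cyclohexene by SeO2 is slow, and low conversion or a second hydroxylation at the other allylic position may limit throughput. The fallback puts the oxygen in with the diene. It sets out from 3 and returns at 8. A Diels–Alder reaction of 3 with commercial (E)-1-acetoxybuta-1,3-diene (Et2AlCl, as in step 2) would give di-(+)-menthyl (1R,2S)-3-acetoxycyclohex-4-ene-1,2-dicarboxylate F2. LiAlH4 would reduce it to (5R,6R)-5,6-bis(hydroxymethyl)cyclohex-2-en-1-ol F3, and silylation of the two primary hydroxyls (TBSCl, imidazole, CH2Cl2, 0 °C) would give 8. Facial selectivity with the substituted diene would have to be checked.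

**Step 2.** Facial selectivity may be lower than needed, or the sense may be opposite to the one assumed. The fallback sets out from 5 and returns at 6. Saponification (KOH, aq. EtOH, reflux) would give (1R,2R)-cyclohex-4-ene-1,2-dicarboxylic acid F4, which would be enriched by crystallisation of its salt with 1-phenylethylamine (the enantiomer that delivers the (1R,2R) acid) and reduced with LiAlH4 to 6. If the sense proves opposite, step 1 is run with (−)-menthol.

**Step 15.** The C1 cation may lose the C2 proton to give the dihydronaphthalene, which would erase C2, or the phenol may react ortho to a methoxy group. The fallback replaces the electrophilic aromatic substitution by transfer of an aryl group from a metal. It sets out from 20 and returns at 23. HCl in Et2O/CH2Cl2 at 0 °C would give [(2R,3R)-7-(benzyloxy)-1-chloro-6,8-dimethoxy-1,2,3,4-tetrahydronaphthalene-2,3-diyl]dimethanediyl diacetate F5. This would be coupled, without a transition metal, with bis[4-(benzyloxy)-3,5-dimethoxyphenyl]zinc F6 (from the aryl bromide by bromine–lithium exchange and ZnCl2) to give [(1S,2R,3R)-7-(benzyloxy)-1-[4-(benzyloxy)-3,5-dimethoxyphenyl]-6,8-dimethoxy-1,2,3,4-tetrahydronaphthalene-2,3-diyl]dimethanediyl diacetate F7. Hydrogenolysis of both benzyl ethers would give 23.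

**Step 8.** O-acylation or double acylation of the enolate may compete with C-acylation. The fallback sets out from 11 and returns at 12. Aldol addition of the lithium enolate of 11 to acetaldehyde would give methyl 2-(benzyloxy)-3-hydroxybutanoate F8, and Dess–Martin oxidation would give 12.

## Further compounds

F1 | step 11 | methyl 2-(benzyloxy)-4-{(4R,5R)-2-bromo-4,5-bis[(tert-butyldimethylsilyloxy)methyl]-3-oxocyclohexyl}-3-methoxybut-2-enoate | O=C1C(Br)C(CC(OC)=C(OCc2ccccc2)C(=O)OC)C[C@@H](CO[Si](C)(C)C(C)(C)C)[C@@H]1CO[Si](C)(C)C(C)(C)C
F2 | step 5 | di-(+)-menthyl (1R,2S)-3-acetoxycyclohex-4-ene-1,2-dicarboxylate (C3 epimers) | CC(=O)OC1C=CC[C@@H](C(=O)O[C@H]2C[C@@H](C)CC[C@@H]2C(C)C)[C@@H]1C(=O)O[C@H]1C[C@@H](C)CC[C@@H]1C(C)C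
F3 | step 5 | (5R,6R)-5,6-bis(hydroxymethyl)cyclohex-2-en-1-ol (C1 epimers) | OC1C=CC[C@@H](CO)[C@@H]1CO
F4 | step 2 | (1R,2R)-cyclohex-4-ene-1,2-dicarboxylic acid | OC(=O)[C@@H]1CC=CC[C@H]1C(=O)O
F5 | step 15 | [(2R,3R)-7-(benzyloxy)-1-chloro-6,8-dimethoxy-1,2,3,4-tetrahydronaphthalene-2,3-diyl]dimethanediyl diacetate (C1 epimers) | ClC1c2c(cc(OC)c(OCc3ccccc3)c2OC)C[C@@H](COC(C)=O)[C@@H]1COC(C)=O
F6 | step 15 | bis[4-(benzyloxy)-3,5-dimethoxyphenyl]zinc | COc1cc([Zn]c2cc(OC)c(OCc3ccccc3)c(OC)c2)cc(OC)c1OCc1ccccc1
F7 | step 15 | [(1S,2R,3R)-7-(benzyloxy)-1-[4-(benzyloxy)-3,5-dimethoxyphenyl]-6,8-dimethoxy-1,2,3,4-tetrahydronaphthalene-2,3-diyl]dimethanediyl diacetate | COc1cc([C@H]2c3c(cc(OC)c(OCc4ccccc4)c3OC)C[C@@H](COC(C)=O)[C@@H]2COC(C)=O)cc(OC)c1OCc1ccccc1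
F8 | step 8 | methyl 2-(benzyloxy)-3-hydroxybutanoate (diastereomers) | COC(=O)C(OCc1ccccc1)C(C)O
A1 | alternative 1 | 4-benzyl-3-[(E)-3-(4-hydroxy-3,5-dimethoxyphenyl)prop-2-enoyl]oxazolidin-2-one (one enantiomer; configuration of the auxiliary not encoded in the SMILES of A1 and A2) | COc1cc(/C=C/C(=O)N2C(Cc3ccccc3)COC2=O)cc(OC)c1O
A2 | alternative 1 | trans-7-hydroxy-1-(4-hydroxy-3,5-dimethoxyphenyl)-6,8-dimethoxy-1,2-dihydronaphthalene-2,3-dicarboxylic acid bis-imide with 4-benzyloxazolidin-2-one | COc1cc([C@H]2c3c(cc(OC)c(O)c3OC)C=C(C(=O)N3C(Cc4ccccc4)COC3=O)[C@@H]2C(=O)N2C(Cc3ccccc3)COC2=O)cc(OC)c1O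
A3 | alternative 2 | [(2R)-6-(benzyloxy)-5,7-dimethoxy-1,2-dihydronaphthalen-2-yl]methyl acetate | c1c(OC)c(OCc2ccccc2)c(OC)c2c1C[C@@H](COC(C)=O)C=C2
A4 | alternative 2 | potassium (acetoxymethyl)trifluoroborate | CC(=O)OC[B-](F)(F)F.[K+]
A5 | alternative 2 | 5-bromo-2-(benzyloxy)-1,3-dimethoxybenzene | COc1cc(Br)cc(OC)c1OCc1ccccc1
A6 | alternative 2 | [(1S,2R,3R)-7-(benzyloxy)-1-[4-(benzyloxy)-3,5-dimethoxyphenyl]-6,8-dimethoxy-1,2,3,4-tetrahydronaphthalene-2,3-diyl]dimethanediyl diacetate | COc1cc([C@H]2c3c(cc(OC)c(OCc4ccccc4)c3OC)C[C@@H](COC(C)=O)[C@@H]2COC(C)=O)cc(OC)c1OCc1ccccc1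
A7 | alternative 3 | dimethyl 2-{(S)-[4-(benzyloxy)-3,5-dimethoxyphenyl][3-(benzyloxy)-6-iodo-2,4-dimethoxyphenyl]methyl}malonate | COc1cc([C@H](C(C(=O)OC)C(=O)OC)c2c(I)cc(OC)c(OCc3ccccc3)c2OC)cc(OC)c1OCc1ccccc1
A8 | alternative 3 | dimethyl (1S,3S)-7-(benzyloxy)-1-[4-(benzyloxy)-3,5-dimethoxyphenyl]-6,8-dimethoxy-3-vinyl-3,4-dihydronaphthalene-2,2(1H)-dicarboxylate | COc1cc([C@H]2c3c(cc(OC)c(OCc4ccccc4)c3OC)C[C@@H](C=C)C2(C(=O)OC)C(=O)OC)cc(OC)c1OCc1ccccc1
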